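**Strategy.** Ring C is cut at O1–C2 and C4–C3. The key step exploits the ortho relation of O1 (on C8a) and C4 (on C4a) on ring A: a salicylaldehyde brings both, and an (E)-cinnamaldehyde brings C2–C3 with ring B. An amine-catalysed oxa-Michael/aldol condensation joins both bonds in one operation and sets C2. The formyl group left on C3 is a traceless activator: it allows nucleophilic, prenyl-safe epoxidation of C3=C4 and leaves as formate once C4 is a ketone, after which C3 settles trans to the C2 aryl group. Both prenyl groups are carried from the start; no electrophilic oxidant is used.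

Key step: step 5

Remark: atoms are numbered as in a flavanone (O1, C2, C3, C4, C4a, C5–C8, C8a; ring B primed); prenyl = 3-methylbut-2-en-1-yl, MOM = methoxymethyl.

Assumption: the sense of induction in step 5 follows the usual model for (S)-diarylprolinol silyl ethers (attack on the Si face of the β-carbon of the iminium ion); should the opposite sense be found, the (R)-catalyst is used.

Step 1
Reactants: 1 2,4,6-trihydroxybenzaldehyde
Product: 2 2,4,6-trihydroxy-3-prenylbenzaldehyde
Conditions: prenyl bromide (1.0 equiv), 10% aq KOH, 0 °C to rt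
Reagents that add atoms: prenyl bromide CC(C)=CCBr
Why: C-alkylation of the ambident phloroglucinol-type phenoxide in water (C-prenylation of a polyphenolate); the two free ring carbons are equivalent, so mono-alkylation can give only one product, and no stereocentre is formed.

Step 2
Reactants: 2 2,4,6-trihydroxy-3-prenylbenzaldehyde
Product: 3 2-hydroxy-4,6-bis(methoxymethoxy)-3-prenylbenzaldehyde
Conditions: MOMCl (2.1 equiv), i-Pr2NEt, CH2Cl2, 0 °C
Reagents that add atoms: chloromethyl methyl ether COCCl
Why: Base-mediated O-alkylation (MOM ether formation); the most acidic 4-OH and the less hindered ortho 6-OH should react, while the 2-OH, flanked by the prenyl group and hydrogen-bonded to the aldehyde, should stay free.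

Step 3
Reactants: 4 3-bromo-4-methoxybenzaldehyde
Product: 5 4-methoxy-3-prenylbenzaldehyde
Conditions: tributyl(prenyl)stannane, Pd(PPh3)4 (5 mol %), DMF, 100 °C
Reagents that add atoms: tributyl(3-methylbut-2-en-1-yl)stannane CCCC[Sn](CCCC)(CCCC)CC=C(C)C
Why: Stille coupling; the prenyl group should be transferred through its unsubstituted allyl terminus to give the linear prenyl arene, and the aldehyde is inert under these neutral conditions.

Step 4
Reactants: 5 4-methoxy-3-prenylbenzaldehyde
Product: 6 (E)-3-(4-methoxy-3-prenylphenyl)prop-2-enal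
Conditions: Ph3P=CHCHO (1.05 equiv), toluene, 80 °C
Reagents that add atoms: (triphenylphosphoranylidene)acetaldehyde O=CC=P(c1ccccc1)(c1ccccc1)c1ccccc1
Why: Wittig reaction with a stabilised formyl ylide should give the (E)-enal, the near-stoichiometric amount of ylide limiting a second homologation.

Step 5
Reactants: 3 2-hydroxy-4,6-bis(methoxymethoxy)-3-prenylbenzaldehyde; 6 (E)-3-(4-methoxy-3-prenylphenyl)prop-2-enal
Product: 8 (2R)-2-(4-methoxy-3-prenylphenyl)-5,7-bis(methoxymethoxy)-8-prenyl-2H-chromene-3-carbaldehyde, via aldol adduct 7 (not isolated)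
Conditions: (S)-2-[diphenyl(trimethylsilyloxy)methyl]pyrrolidine (20 mol %), 2-nitrobenzoic acid (20 mol %), 4 Å molecular sieves, toluene, 25 °C
Reagents that add atoms: none
Why: Condensation of 6 with the secondary amine gives an (E)-iminium ion; the free 2-OH of 3 adds to its β-carbon (oxa-Michael, O1–C2) and the resulting enamine attacks the neighbouring aldehyde carbon (intramolecular aldol, C3–C4) to give 7, whose dehydration makes the sequence irreversible and, after hydrolysis, releases 8 and the amine. This is the known amine-catalysed domino oxa-Michael/aldol condensation of salicylaldehydes with cinnamaldehydes to 2H-chromene-3-carbaldehydes. Ring C closes in the aldol event as a 6-(enolexo)-exo-trig cyclisation. The only stereocentre that is kept, C2, is set in the C–O bond formation by the catalyst: the diphenyl(silyloxy)methyl group shields one face of the iminium ion, so the phenol should add to the Si face of the β-carbon, which corresponds to (R) at C2 of 8. The step needs regioselectivity among the three ring A oxygens, secured because only the OH next to the prenyl group is free (O-4 and O-6 are MOM ethers), and it needs 3 to act only as aldol acceptor, secured because its aldehyde has no α-hydrogen.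

Step 6
Reactants: 8 (2R)-2-(4-methoxy-3-prenylphenyl)-5,7-bis(methoxymethoxy)-8-prenyl-2H-chromene-3-carbaldehyde
Product: 9 (2R,3S,4S)-3,4-epoxy-2-(4-methoxy-3-prenylphenyl)-5,7-bis(methoxymethoxy)-8-prenylchromane-3-carbaldehyde
Conditions: 30% aq H2O2, NaOH (0.3 equiv), MeOH, 0 °C
Reagents that add atoms: hydrogen peroxide OO
Why: Weitz–Scheffer nucleophilic epoxidation: hydroperoxide adds to C4 of the enal and the enolate closes on oxygen from the face opposite to the 2-aryl group, while the electron-rich prenyl alkenes do not react with a nucleophilic oxidant; the C3/C4 configuration is provisional (C3 is re-set in step 7, C4 becomes a ketone).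

Step 7
Reactants: 9 (2R,3S,4S)-3,4-epoxy-2-(4-methoxy-3-prenylphenyl)-5,7-bis(methoxymethoxy)-8-prenylchromane-3-carbaldehyde
Product: 11 (2R,3R)-3-hydroxy-2-(4-methoxy-3-prenylphenyl)-5,7-bis(methoxymethoxy)-8-prenylchroman-4-one, via hydroxy keto aldehyde 10 (not isolated)
Conditions: DMSO, Sc(OTf)3 (5 mol %), 40 °C; then Et3N, MeOH, 0 °C to rt
Reagents that add atoms: dimethyl sulfoxide CS(C)=O
Why: Lewis-acid-assisted opening of the epoxide at the benzylic C4 by DMSO and loss of Me2S from the alkoxysulfonium ion (Kornblum-type oxidation of an epoxide to an α-hydroxy ketone) should give 10, whose non-enolisable β-keto aldehyde is cleaved by methanol/Et3N (retro-Claisen deformylation); protonation and enol-mediated equilibration at C3 should place the 3-OH trans to the 2-aryl group (both equatorial, 3R), C2 being untouched.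

Step 8
Reactants: 11 (2R,3R)-3-hydroxy-2-(4-methoxy-3-prenylphenyl)-5,7-bis(methoxymethoxy)-8-prenylchroman-4-one
Product: 12 (2R,3R)-3,5,7-trihydroxy-2-(4-methoxy-3-prenylphenyl)-8-prenylchroman-4-one (CNP0233452.1)
Conditions: 3 M aq HCl, MeOH, 40 °C
Reagents that add atoms: none
Why: Acid-catalysed acetal exchange with methanol removes both MOM ethers; the mild acid and temperature should spare the prenyl groups (no cyclisation onto the 7-OH) and the α-ketol, so that the (2R,3R) centres are kept.

**Compound list**

1 | 2,4,6-trihydroxybenzaldehyde | O=Cc1c(O)cc(O)cc1O | starting material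
2 | 2,4,6-trihydroxy-3-prenylbenzaldehyde | O=Cc1c(O)cc(O)c(CC=C(C)C)c1O | intermediate
3 | 2-hydroxy-4,6-bis(methoxymethoxy)-3-prenylbenzaldehyde | O=Cc1c(OCOC)cc(OCOC)c(CC=C(C)C)c1O | intermediate
4 | 3-bromo-4-methoxybenzaldehyde | COc1ccc(C=O)cc1Br | starting material
5 | 4-methoxy-3-prenylbenzaldehyde | COc1ccc(C=O)cc1CC=C(C)C | intermediate
6 | (E)-3-(4-methoxy-3-prenylphenyl)prop-2-enal | COc1ccc(/C=C/C=O)cc1CC=C(C)C | intermediate
7 | (2S)-4-hydroxy-2-(4-methoxy-3-prenylphenyl)-5,7-bis(methoxymethoxy)-8-prenylchromane-3-carbaldehyde (aldol adduct; same spatial arrangement at C2 as in 8, C3 and C4 not assigned; not isolated) | COc1ccc([C@H]2Oc3c(CC=C(C)C)c(OCOC)cc(OCOC)c3C(O)C2C=O)cc1CC=C(C)C | intermediate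
8 | (2R)-2-(4-methoxy-3-prenylphenyl)-5,7-bis(methoxymethoxy)-8-prenyl-2H-chromene-3-carbaldehyde | COc1ccc([C@H]2Oc3c(CC=C(C)C)c(OCOC)cc(OCOC)c3C=C2C=O)cc1CC=C(C)C | intermediate
9 | (2R,3S,4S)-3,4-epoxy-2-(4-methoxy-3-prenylphenyl)-5,7-bis(methoxymethoxy)-8-prenylchromane-3-carbaldehyde (epoxide oxygen trans to the 2-aryl group) | COc1ccc([C@H]2Oc3c(CC=C(C)C)c(OCOC)cc(OCOC)c3[C@@H]4O[C@]24C=O)cc1CC=C(C)C | intermediate
10 | (2R,3S)-3-hydroxy-2-(4-methoxy-3-prenylphenyl)-5,7-bis(methoxymethoxy)-4-oxo-8-prenylchromane-3-carbaldehyde (3-OH trans to the 2-aryl group; not isolated) | COc1ccc([C@H]2Oc3c(CC=C(C)C)c(OCOC)cc(OCOC)c3C(=O)[C@@]2(O)C=O)cc1CC=C(C)C | intermediate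
11 | (2R,3R)-3-hydroxy-2-(4-methoxy-3-prenylphenyl)-5,7-bis(methoxymethoxy)-8-prenylchroman-4-one | COc1ccc([C@H]2Oc3c(CC=C(C)C)c(OCOC)cc(OCOC)c3C(=O)[C@@H]2O)cc1CC=C(C)C | intermediate
12 | (2R,3R)-3,5,7-trihydroxy-2-(4-methoxy-3-prenylphenyl)-8-prenylchroman-4-one (CNP0233452.1) | COc1ccc([C@H]2Oc3c(CC=C(C)C)c(O)cc(O)c3C(=O)[C@@H]2O)cc1CC=C(C)C | target

**Step count and risks**

Total step count: 8. Longest linear sequence: 6 steps (steps 1, 2, 5, 6, 7, 8, or equally 3, 4, 5, 6, 7, 8).

Risk 1 (step 7). After ionisation at C4 the formyl group may migrate from C3 to C4 (semipinacol shift) faster than DMSO is captured, or the enolate formed on deformylation may open ring C by β-elimination of O1 and so lose the C2 configuration. The fallback sets out from 8 and removes the formyl group before any oxygen is brought in. Decarbonylation of 8 (RhCl(PPh3)3, 1 equiv, toluene, 110 °C; Tsuji–Wilkinson reaction) should give (2S)-2-(4-methoxy-3-prenylphenyl)-5,7-bis(methoxymethoxy)-8-prenyl-2H-chromene F1 (same spatial arrangement at C2 as in 8). Jacobsen epoxidation ((S,S)-MnCl(salen), salen = N,N'-bis(3,5-di-tert-butylsalicylidene)cyclohexane-1,2-diamine dianion, the enantiomer that gives (3S,4S)-epoxides from 2H-chromenes; NaOCl, 4-phenylpyridine N-oxide, CH2Cl2, 0 °C) prefers the conjugated cis-alkene to the isolated prenyl alkenes, and both the catalyst and the 2-aryl group direct oxygen to the face anti to the aryl group; it should give (2R,3S,4S)-3,4-epoxy-2-(4-methoxy-3-prenylphenyl)-5,7-bis(methoxymethoxy)-8-prenylchromane F2. F2, used crude, is oxidised with DMSO under the conditions of step 7 (no deformylation is needed); the epoxide oxygen becomes the 3-OH trans to the aryl group and the route is rejoined at 11.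

Risk 2 (step 5). The hindered, hydrogen-bonded phenol of 3 may add slowly and reversibly to the electron-rich iminium ion of 6, so that turnover is poor and the enantiomeric excess is eroded by retro-oxa-Michael reaction. The fallback sets out from 3 and 6 and moves the stereocontrol from the annulation to a kinetic resolution. The same two bonds are closed without asymmetric induction (K2CO3, 1,4-dioxane, 100 °C, oxa-Michael/aldol condensation) to give racemic 8, that is 8 together with its enantiomer (2S)-2-(4-methoxy-3-prenylphenyl)-5,7-bis(methoxymethoxy)-8-prenyl-2H-chromene-3-carbaldehyde F3. Decarbonylation as in the first fallback gives the racemic chromene, F1 together with its enantiomer (2R)-2-(4-methoxy-3-prenylphenyl)-5,7-bis(methoxymethoxy)-8-prenyl-2H-chromene F4. The Jacobsen epoxidation with (S,S)-MnCl(salen) is then run to about half conversion as a kinetic resolution of the racemic chromene: F1 is the matched enantiomer and should be converted into F2, while F4 is left and separated. F2 is oxidised with DMSO as above and the route is rejoined at 11.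

Risk 3 (step 2). Discrimination between the two ortho hydroxyl groups may be poor (alkylation of the 2-OH next to the prenyl group instead of the 6-OH), which would lead to the 6-prenyl isomer after ring closure. The fallback sets out from 1 and fixes the regiochemistry by a sigmatropic shift. MOMCl (2.1 equiv)/i-Pr2NEt on 1 gives the symmetric 2-hydroxy-4,6-bis(methoxymethoxy)benzaldehyde F5, for which no regiochemical question arises. Allyl bromide/K2CO3 in acetone gives 2-(allyloxy)-4,6-bis(methoxymethoxy)benzaldehyde F6. Aromatic Claisen rearrangement (N,N-diethylaniline, 190 °C) can deliver the allyl group only to the one free ortho carbon and should give 3-allyl-2-hydroxy-4,6-bis(methoxymethoxy)benzaldehyde F7. Cross-metathesis of F7 with 2-methylbut-2-ene (second-generation Grubbs catalyst, CH2Cl2, 40 °C) converts the allyl into the prenyl group and rejoins the route at 3.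

Further compounds

F1 | step 7 | (2S)-2-(4-methoxy-3-prenylphenyl)-5,7-bis(methoxymethoxy)-8-prenyl-2H-chromene | COc1ccc([C@H]2Oc3c(CC=C(C)C)c(OCOC)cc(OCOC)c3C=C2)cc1CC=C(C)C
F2 | step 7 | (2R,3S,4S)-3,4-epoxy-2-(4-methoxy-3-prenylphenyl)-5,7-bis(methoxymethoxy)-8-prenylchromane | COc1ccc([C@H]2Oc3c(CC=C(C)C)c(OCOC)cc(OCOC)c3[C@@H]4O[C@H]24)cc1CC=C(C)C
F3 | step 5 | (2S)-2-(4-methoxy-3-prenylphenyl)-5,7-bis(methoxymethoxy)-8-prenyl-2H-chromene-3-carbaldehyde (enantiomer of 8) | COc1ccc([C@@H]2Oc3c(CC=C(C)C)c(OCOC)cc(OCOC)c3C=C2C=O)cc1CC=C(C)C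
F4 | step 5 | (2R)-2-(4-methoxy-3-prenylphenyl)-5,7-bis(methoxymethoxy)-8-prenyl-2H-chromene (enantiomer of F1) | COc1ccc([C@@H]2Oc3c(CC=C(C)C)c(OCOC)cc(OCOC)c3C=C2)cc1CC=C(C)C
F5 | step 2 | 2-hydroxy-4,6-bis(methoxymethoxy)benzaldehyde | O=Cc1c(O)cc(OCOC)cc1OCOC
F6 | step 2 | 2-(allyloxy)-4,6-bis(methoxymethoxy)benzaldehyde | O=Cc1c(OCC=C)cc(OCOC)cc1OCOC
F7 | step 2 | 3-allyl-2-hydroxy-4,6-bis(methoxymethoxy)benzaldehyde | O=Cc1c(OCOC)cc(OCOC)c(CC=C)c1O
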